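A direct plan would build the chain outward from ring A: an ortho-hydroxybenzhydrol would be dehydrated to the ortho-quinone methide A1, a carbene-catalysed homoenolate annulation with an enal would join C1 to C2 and close the benzoxepinone A2, enolate methylation would give A3, and opening with an aryl Grignard reagent would give the ketone A4, to be acylated on ring A and hydrogenolysed.
Its weakest steps would be:
- the annulation, because the trans relation at the diarylmethine would rest on one transition-state model and the electron-rich methide would be a sluggish acceptor that dimerises easily;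
- the methylation, because aryl ester enolates expel phenoxide to give ketenes and the flexible seven-membered ring would offer little facial bias;
- the final reduction, which would have to take the epimerisable α-methyl aryl ketone of A4 down to CH2 while sparing the second aryl ketone.

The new route rests on a γ-butyrolactone template. The methyl carbons on C2 and C3 of the butyl chain (C1 = diarylmethine, C4 = benzylic CH2) are 1,4-related, so they are tied through oxygen as lactone carbonyl and OCH2. C3 then is a ring stereocentre set by auxiliary alkylation, C2 the enolisable α-carbon, and C1 the exocyclic β-carbon of an (E)-arylidene enoate. The key step adds the ring A aryl cuprate to C1 anti to the pseudoaxial benzyl group on C3: it forms the ring A–C1 bond, fixes C1, and lets C2 settle trans. Quinone methide, aryl-ester enolate and ketone α-stereocentre disappear; C4 is CH2 from the start.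

Key step: step 5

Remark on numbering: lactone positions are O1, C2(=O), C3, C4, C5. Lactone C3 and C4 become chain C2 and C3, lactone C2 and C5 become the two methyl groups, and ring A is the phloroglucinol ring.

Step 1
Reactants: 1 3-[4-(benzyloxy)phenyl]propanoic acid; 2 pivaloyl chloride; 3 (4R)-4-benzyl-1,3-oxazolidin-2-one
Product: 5 (4R)-4-benzyl-3-{3-[4-(benzyloxy)phenyl]propanoyl}-1,3-oxazolidin-2-one, via mixed pivalic anhydride 4 (not isolated)
Conditions: 2 (1.1 equiv), Et3N (2.5 equiv), THF, −20 °C; then 3, LiCl (1.1 equiv), −20 °C to rt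
Reagents that add atoms: (4R)-4-benzyl-1,3-oxazolidin-2-one (3), O=C1N[C@H](Cc2ccccc2)CO1
Why: N-acylation of the oxazolidinone through the mixed anhydride, in which the hindered pivaloyl carbonyl is not attacked; no stereocentre is formed.

Step 2
Reactants: 5 acyl oxazolidinone; 6 tert-butyl bromoacetate
Product: 8 tert-butyl (3S)-3-{[(4R)-4-benzyl-2-oxo-1,3-oxazolidin-3-yl]carbonyl}-4-[4-(benzyloxy)phenyl]butanoate, via sodium enolate 7 (not isolated)
Conditions: NaN(SiMe3)2 (1.1 equiv), THF, −78 °C; 6 (1.5 equiv), −78 to −40 °C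
Reagents that add atoms: tert-butyl bromoacetate (6), CC(C)(C)OC(=O)CBr
Why: Evans asymmetric alkylation: the chelated Z-enolate should be alkylated on the face away from the benzyl group of the (R)-auxiliary, which sets the future chain C3 as (S).

Step 3
Reactants: 8 alkylated imide
Product: 10 (4S)-4-{[4-(benzyloxy)phenyl]methyl}oxolan-2-one, via hydroxy ester 9 (not isolated)
Conditions: LiBH4 (1.5 equiv), MeOH (1.5 equiv), THF, 0 °C; aq. NH4Cl; crude, TsOH·H2O (10 mol %), toluene, 80 °C
Reagents that add atoms: none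
Why: Reductive cleavage of the auxiliary (LiBH4 reduces the imide carbonyl and spares the tert-butyl ester) and acid-catalysed lactonisation; the stereocentre becomes the non-acidic lactone C4 and keeps its configuration.

Step 4
Reactants: 10 lactone; 11 4-(benzyloxy)benzaldehyde; 12 methanesulfonyl chloride
Product: 15 (3E,4S)-3-{[4-(benzyloxy)phenyl]methylidene}-4-{[4-(benzyloxy)phenyl]methyl}oxolan-2-one, via lithium aldolate 13 (not isolated), via aldol mesylate 14 (not isolated)
Conditions: LiN(SiMe3)2 (1.1 equiv), THF, −78 °C; 11 (1.1 equiv); 12 (1.3 equiv), −78 to 0 °C; DBU (3 equiv), 0 °C to rt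
Reagents that add atoms: 4-(benzyloxy)benzaldehyde (11), O=Cc1ccc(OCc2ccccc2)cc1
Why: Aldol condensation (enolate addition, then E1cB loss of mesylate): the conjugated (E)-alkene with the aryl group syn to lactone C4 should be the thermodynamic product, and C4 is not acidic and stays (S).

Step 5
Reactants: 15 (E)-arylidene lactone; 16 1,3,5-tris(benzyloxy)benzene; 17 chlorotrimethylsilane
Product: 22 (3S,4S)-3-{(R)-[4-(benzyloxy)phenyl][2,4,6-tris(benzyloxy)phenyl]methyl}-4-{[4-(benzyloxy)phenyl]methyl}oxolan-2-one, via aryllithium 18 (not isolated), via diaryl cuprate 19 (not isolated), via silyl ketene acetal 20 (not isolated), via cis lactone 21 (not isolated)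
Conditions: 16 (2.2 equiv), n-BuLi (2.1 equiv), THF, 0 °C; CuBr·SMe2 (1.05 equiv), −40 °C; 15, Me3SiCl (2 equiv), −78 to −20 °C; aq. NH4Cl; crude, DBU (0.2 equiv), CH2Cl2, rt
Reagents that add atoms: 1,3,5-tris(benzyloxy)benzene (16), c1c(OCc2ccccc2)cc(OCc2ccccc2)cc1OCc1ccccc1
Why: Gilman conjugate addition accelerated by Me3SiCl: the soft diaryl cuprate should form a copper–alkene π-complex with the s-cis exocyclic enoate, add at the β-carbon C1 and reductively eliminate the ring A–C1 bond, and the enolate is trapped as silyl ketene acetal 20, so that 1,4-addition prevails over attack at the carbonyl. The closest known reaction type is the cuprate 1,4-addition to α-alkylidene γ-butyrolactones; no ring is closed in this step. C1 is set by the template: in the (E)-alkene the aryl group lies syn to lactone C4, allylic 1,3-strain turns the C4 benzyl group pseudoaxial over one face of the exocyclic double bond, and the cuprate should enter from the other face, which with (4S) gives (R) at C1. Lactone C3 (the future chain C2) is set afterwards by thermodynamics: hydrolysis of 20 gives some cis lactone 21, and DBU equilibrates this single acidic centre to the trans (3S,4S) isomer, in which the two large groups avoid each other. The step needs facial selectivity and retention of the (E) geometry, which the rigid five-membered ring and the non-ionising conditions should secure, and it needs metalation of 16 at a ring carbon flanked by two benzyloxy groups, the doubly activated ortho position.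

Step 6
Reactants: 22 trans lactone
Product: 23 (2S,3S)-2-{(R)-[4-(benzyloxy)phenyl][2,4,6-tris(benzyloxy)phenyl]methyl}-3-{[4-(benzyloxy)phenyl]methyl}butane-1,4-diol
Conditions: LiAlH4 (2 equiv), THF, 0 °C to rt
Reagents that add atoms: none
Why: LiAlH4 reduction of the lactone cuts the template open to the 1,4-diol; chain C2 loses its acidity, so the three stereocentres are fixed from here on.

Step 7
Reactants: 23 diol; 12 methanesulfonyl chloride
Product: 24 (2S,3S)-2-{(R)-[4-(benzyloxy)phenyl][2,4,6-tris(benzyloxy)phenyl]methyl}-3-{[4-(benzyloxy)phenyl]methyl}butane-1,4-diyl dimethanesulfonate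
Conditions: 12 (3 equiv), Et3N (4 equiv), CH2Cl2, −10 °C
Reagents that add atoms: methanesulfonyl chloride (12), CS(=O)(=O)Cl
Why: Mesylation of both primary alcohols with excess reagent in the cold, so that the second sulfonylation should outrun ring closure of the monomesylate to an oxolane; no stereocentre is touched.

Step 8
Reactants: 24 dimesylate
Product: 25 1,3,5-tris(benzyloxy)-2-{(1R,2R,3S)-1,4-bis[4-(benzyloxy)phenyl]-2,3-dimethylbutyl}benzene
Conditions: LiBEt3H (6 equiv), THF, 0 to 50 °C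
Reagents that add atoms: none
Why: SN2 displacement of both primary mesylates by the strongly nucleophilic triethylborohydride turns the two former ring carbons into the methyl groups on C2 and C3; the stereocentres are not involved.

Step 9
Reactants: 25 dimethyl compound; 26 3-(4-methoxyphenyl)propanoyl chloride
Product: 27 1-{2,4,6-tris(benzyloxy)-3-[(1R,2R,3S)-1,4-bis[4-(benzyloxy)phenyl]-2,3-dimethylbutyl]phenyl}-3-(4-methoxyphenyl)propan-1-one
Conditions: 26 (1.2 equiv), SnCl4 (1.2 equiv), CH2Cl2, −78 to −40 °C; cold aq. NaHCO3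
Reagents that add atoms: 3-(4-methoxyphenyl)propanoyl chloride (26), COc1ccc(CCC(=O)Cl)cc1
Why: Friedel–Crafts acylation at one of the two equivalent free positions of the tris(benzyloxy) ring, which is far more nucleophilic than the mono-alkoxy rings and is deactivated after the first acylation; the low temperature should keep the acid-labile diarylmethine bond intact.

Step 10
Reactants: 27 pentabenzyl ether
Product: 28 1-{2,4,6-trihydroxy-3-[(1R,2R,3S)-1,4-bis(4-hydroxyphenyl)-2,3-dimethylbutyl]phenyl}-3-(4-methoxyphenyl)propan-1-one (target)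
Conditions: H2 (1 atm), 10% Pd/C, EtOAc–MeOH 1:1, rt
Reagents that add atoms: none
Why: Catalytic hydrogenolysis of the five benzyl ethers under neutral conditions; the hydrogen-bonded trihydroxyphenyl ketone, the aryl methyl ether and the three stereocentres should be inert.

Compound list
1 | 3-[4-(benzyloxy)phenyl]propanoic acid | OC(=O)CCc1ccc(OCc2ccccc2)cc1 | starting material
2 | pivaloyl chloride | CC(C)(C)C(=O)Cl | starting material
3 | (4R)-4-benzyl-1,3-oxazolidin-2-one | O=C1N[C@H](Cc2ccccc2)CO1 | starting material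
4 | 3-[4-(benzyloxy)phenyl]propanoic pivalic anhydride | CC(C)(C)C(=O)OC(=O)CCc1ccc(OCc2ccccc2)cc1 | intermediate (not isolated)
5 | (4R)-4-benzyl-3-{3-[4-(benzyloxy)phenyl]propanoyl}-1,3-oxazolidin-2-one | O=C(CCc1ccc(OCc2ccccc2)cc1)N1[C@H](Cc2ccccc2)COC1=O | intermediate
6 | tert-butyl bromoacetate | CC(C)(C)OC(=O)CBr | starting material
7 | sodium Z-enolate of 5 | [Na]O/C(=C\Cc1ccc(OCc2ccccc2)cc1)N1[C@H](Cc2ccccc2)COC1=O | intermediate (not isolated)
8 | tert-butyl (3S)-3-{[(4R)-4-benzyl-2-oxo-1,3-oxazolidin-3-yl]carbonyl}-4-[4-(benzyloxy)phenyl]butanoate | CC(C)(C)OC(=O)C[C@H](Cc1ccc(OCc2ccccc2)cc1)C(=O)N1[C@H](Cc2ccccc2)COC1=O | intermediate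
9 | tert-butyl (3S)-4-[4-(benzyloxy)phenyl]-3-(hydroxymethyl)butanoate | CC(C)(C)OC(=O)C[C@H](Cc1ccc(OCc2ccccc2)cc1)CO | intermediate (not isolated)
10 | (4S)-4-{[4-(benzyloxy)phenyl]methyl}oxolan-2-one | O=C1OC[C@@H](Cc2ccc(OCc3ccccc3)cc2)C1 | intermediate
11 | 4-(benzyloxy)benzaldehyde | O=Cc1ccc(OCc2ccccc2)cc1 | starting material
12 | methanesulfonyl chloride | CS(=O)(=O)Cl | starting material
13 | lithium alkoxide of (4S)-3-{[4-(benzyloxy)phenyl](hydroxy)methyl}-4-{[4-(benzyloxy)phenyl]methyl}oxolan-2-one (epimers at C3 and the carbinol carbon) | O=C1OC[C@@H](Cc2ccc(OCc3ccccc3)cc2)C1C(O[Li])c1ccc(OCc2ccccc2)cc1 | intermediate (not isolated)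
14 | methanesulfonate of the aldol from 10 and 11 (epimers at C3 and the carbinol carbon) | O=C1OC[C@@H](Cc2ccc(OCc3ccccc3)cc2)C1C(OS(C)(=O)=O)c1ccc(OCc2ccccc2)cc1 | intermediate (not isolated)
15 | (3E,4S)-3-{[4-(benzyloxy)phenyl]methylidene}-4-{[4-(benzyloxy)phenyl]methyl}oxolan-2-one | O=C1OC[C@@H](Cc2ccc(OCc3ccccc3)cc2)/C1=C\c1ccc(OCc2ccccc2)cc1 | intermediate
16 | 1,3,5-tris(benzyloxy)benzene | c1c(OCc2ccccc2)cc(OCc2ccccc2)cc1OCc1ccccc1 | starting material
17 | chlorotrimethylsilane | C[Si](C)(C)Cl | starting material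
18 | [2,4,6-tris(benzyloxy)phenyl]lithium | [Li]c1c(OCc2ccccc2)cc(OCc2ccccc2)cc1OCc1ccccc1 | intermediate (not isolated)
19 | lithium bis[2,4,6-tris(benzyloxy)phenyl]cuprate | [Li+].[Cu-](c1c(OCc2ccccc2)cc(OCc2ccccc2)cc1OCc1ccccc1)c1c(OCc2ccccc2)cc(OCc2ccccc2)cc1OCc1ccccc1 | intermediate (not isolated)
20 | trimethylsilyl ketene acetal of 22 (2-trimethylsilyloxy-4,5-dihydrofuran; C4 and the diarylmethine configured as in 22) | C[Si](C)(C)OC1=C([C@H](c2ccc(OCc3ccccc3)cc2)c2c(OCc3ccccc3)cc(OCc3ccccc3)cc2OCc2ccccc2)[C@H](Cc2ccc(OCc3ccccc3)cc2)CO1 | intermediate (not isolated)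
21 | (3R,4S)-3-{(R)-[4-(benzyloxy)phenyl][2,4,6-tris(benzyloxy)phenyl]methyl}-4-{[4-(benzyloxy)phenyl]methyl}oxolan-2-one (cis) | O=C1OC[C@@H](Cc2ccc(OCc3ccccc3)cc2)[C@H]1[C@H](c1ccc(OCc2ccccc2)cc1)c1c(OCc2ccccc2)cc(OCc2ccccc2)cc1OCc1ccccc1 | intermediate (not isolated)
22 | (3S,4S)-3-{(R)-[4-(benzyloxy)phenyl][2,4,6-tris(benzyloxy)phenyl]methyl}-4-{[4-(benzyloxy)phenyl]methyl}oxolan-2-one (trans) | O=C1OC[C@@H](Cc2ccc(OCc3ccccc3)cc2)[C@@H]1[C@H](c1ccc(OCc2ccccc2)cc1)c1c(OCc2ccccc2)cc(OCc2ccccc2)cc1OCc1ccccc1 | intermediate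
23 | (2S,3S)-2-{(R)-[4-(benzyloxy)phenyl][2,4,6-tris(benzyloxy)phenyl]methyl}-3-{[4-(benzyloxy)phenyl]methyl}butane-1,4-diol | OC[C@@H]([C@H](c1ccc(OCc2ccccc2)cc1)c1c(OCc2ccccc2)cc(OCc2ccccc2)cc1OCc1ccccc1)[C@@H](CO)Cc1ccc(OCc2ccccc2)cc1 | intermediate
24 | (2S,3S)-2-{(R)-[4-(benzyloxy)phenyl][2,4,6-tris(benzyloxy)phenyl]methyl}-3-{[4-(benzyloxy)phenyl]methyl}butane-1,4-diyl dimethanesulfonate | CS(=O)(=O)OC[C@@H]([C@H](c1ccc(OCc2ccccc2)cc1)c1c(OCc2ccccc2)cc(OCc2ccccc2)cc1OCc1ccccc1)[C@@H](COS(C)(=O)=O)Cc1ccc(OCc2ccccc2)cc1 | intermediate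
25 | 1,3,5-tris(benzyloxy)-2-{(1R,2R,3S)-1,4-bis[4-(benzyloxy)phenyl]-2,3-dimethylbutyl}benzene | C[C@@H]([C@H](c1ccc(OCc2ccccc2)cc1)c1c(OCc2ccccc2)cc(OCc2ccccc2)cc1OCc1ccccc1)[C@@H](C)Cc1ccc(OCc2ccccc2)cc1 | intermediate
26 | 3-(4-methoxyphenyl)propanoyl chloride | COc1ccc(CCC(=O)Cl)cc1 | starting material
27 | 1-{2,4,6-tris(benzyloxy)-3-[(1R,2R,3S)-1,4-bis[4-(benzyloxy)phenyl]-2,3-dimethylbutyl]phenyl}-3-(4-methoxyphenyl)propan-1-one | COc1ccc(CCC(=O)c2c(OCc3ccccc3)cc(OCc3ccccc3)c([C@@H](c3ccc(OCc4ccccc4)cc3)[C@H](C)[C@@H](C)Cc3ccc(OCc4ccccc4)cc3)c2OCc2ccccc2)cc1 | intermediate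
28 | 1-{2,4,6-trihydroxy-3-[(1R,2R,3S)-1,4-bis(4-hydroxyphenyl)-2,3-dimethylbutyl]phenyl}-3-(4-methoxyphenyl)propan-1-one | COc1ccc(CCC(=O)c2c(O)cc(O)c([C@@H](c3ccc(O)cc3)[C@H](C)[C@@H](C)Cc3ccc(O)cc3)c2O)cc1 | target

Total step count: 10. Longest linear sequence: 10 steps (1 to 28, fully linear).

Steps most likely to fail

Step 5. The doubly ortho-substituted aryl group may transfer too slowly from copper to the β-aryl enoate carbon, the cuprate may attack both faces, or benzylic lithiation of 16 may compete with ring metalation. The fallback sets out from 15 and 16 and makes the same bond by Friedel–Crafts conjugate addition: Sc(OTf)3 (10 mol %) in CH2Cl2–(CF3)2CHOH at 0 °C would let the neutral arene attack C1 of the Lewis-acid-bound s-cis enoate from the face away from the benzyl group. Tautomerisation would give cis lactone 21 and its epimer, and the DBU treatment of the main route would bring the material back at 22; no compound outside the list would be made (F0).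

Step 9. The Lewis acid may ionise the bond between the diarylmethine carbon and ring A (loss or scrambling of C1), or strip benzyl groups. The fallback sets out from 25 and brings the acyl group in by halogen–metal exchange.
- N-Bromosuccinimide (1.0 equiv, CH2Cl2, −78 °C) would brominate the free position of ring A to give 1,3,5-tris(benzyloxy)-2-bromo-4-{(1R,2R,3S)-1,4-bis[4-(benzyloxy)phenyl]-2,3-dimethylbutyl}benzene F1.
- Acid chloride 26 with N,O-dimethylhydroxylamine hydrochloride and pyridine would give N-methoxy-N-methyl-3-(4-methoxyphenyl)propanamide F2.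
- F1 with t-BuLi (2 equiv, THF, −78 °C) would give {2,4,6-tris(benzyloxy)-3-[(1R,2R,3S)-1,4-bis[4-(benzyloxy)phenyl]-2,3-dimethylbutyl]phenyl}lithium F3, whose addition to F2 would come back to the route at 27.

Step 8. Hydride displacement at the two β-branched primary carbons may stall, and ring closure by a neighbouring benzyloxy oxygen may then take over. The fallback sets out from diol 23 and makes the deoxygenation a radical process: I2, PPh3 and imidazole (toluene, 60 °C) would give (2S,3S)-2-{(R)-[4-(benzyloxy)phenyl][2,4,6-tris(benzyloxy)phenyl]methyl}-3-{[4-(benzyloxy)phenyl]methyl}-1,4-diiodobutane F4, and Bu3SnH with azobisisobutyronitrile (toluene, 80 °C) would reduce both carbon–iodine bonds and come back to the route at 25.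

Further compounds
F0 | step 5 | none | none
F1 | step 9 | 1,3,5-tris(benzyloxy)-2-bromo-4-{(1R,2R,3S)-1,4-bis[4-(benzyloxy)phenyl]-2,3-dimethylbutyl}benzene | C[C@@H]([C@H](c1ccc(OCc2ccccc2)cc1)c1c(OCc2ccccc2)cc(OCc2ccccc2)c(Br)c1OCc1ccccc1)[C@@H](C)Cc1ccc(OCc2ccccc2)cc1
F2 | step 9 | N-methoxy-N-methyl-3-(4-methoxyphenyl)propanamide | COc1ccc(CCC(=O)N(C)OC)cc1
F3 | step 9 | {2,4,6-tris(benzyloxy)-3-[(1R,2R,3S)-1,4-bis[4-(benzyloxy)phenyl]-2,3-dimethylbutyl]phenyl}lithium | C[C@@H]([C@H](c1ccc(OCc2ccccc2)cc1)c1c(OCc2ccccc2)cc(OCc2ccccc2)c([Li])c1OCc1ccccc1)[C@@H](C)Cc1ccc(OCc2ccccc2)cc1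
F4 | step 8 | (2S,3S)-2-{(R)-[4-(benzyloxy)phenyl][2,4,6-tris(benzyloxy)phenyl]methyl}-3-{[4-(benzyloxy)phenyl]methyl}-1,4-diiodobutane | IC[C@@H]([C@H](c1ccc(OCc2ccccc2)cc1)c1c(OCc2ccccc2)cc(OCc2ccccc2)cc1OCc1ccccc1)[C@@H](CI)Cc1ccc(OCc2ccccc2)cc1
A1 | direct plan | (6Z)-3,5-bis(benzyloxy)-6-{[4-(benzyloxy)phenyl]methylidene}cyclohexa-2,4-dien-1-one | O=C1C=C(OCc2ccccc2)C=C(OCc2ccccc2)/C1=C/c1ccc(OCc2ccccc2)cc1
A2 | direct plan | (4R,5R)-6,8-bis(benzyloxy)-5-[4-(benzyloxy)phenyl]-4-methyl-4,5-dihydro-1-benzoxepin-2(3H)-one | O=C1C[C@@H](C)[C@H](c2ccc(OCc3ccccc3)cc2)c2c(OCc3ccccc3)cc(OCc3ccccc3)cc2O1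
A3 | direct plan | (3R,4S,5R)-6,8-bis(benzyloxy)-5-[4-(benzyloxy)phenyl]-3,4-dimethyl-4,5-dihydro-1-benzoxepin-2(3H)-one | O=C1[C@H](C)[C@@H](C)[C@H](c2ccc(OCc3ccccc3)cc2)c2c(OCc3ccccc3)cc(OCc3ccccc3)cc2O1
A4 | direct plan | (2R,3S,4R)-1,4-bis[4-(benzyloxy)phenyl]-4-[2,4-bis(benzyloxy)-6-hydroxyphenyl]-2,3-dimethylbutan-1-one | O=C(c1ccc(OCc2ccccc2)cc1)[C@H](C)[C@@H](C)[C@H](c1ccc(OCc2ccccc2)cc1)c1c(O)cc(OCc2ccccc2)cc1OCc1ccccc1
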